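Run this flask on one clock: freeze what hardly moves, free catalyst and dissolved gas, and read the substrate off a single exponential.

- cedar: substrate 0.10 M; gas phase 3.5 mM (held); catalyst 8.1 mM; added ligand 12 mM; time 4.0 h
- oak: substrate 0.10 M; gas phase 3.5 mM (held); catalyst 8.1 mM; added ligand 12 mM; time 12 h

    catalyst + added ligand ⇌ idle complex, settled at all times (K1 = 2500 M⁻¹)
    substrate + dissolved gas + catalyst → catalyst + product (k2 = 690 M⁻² min⁻¹)
    2 substrate → homo dimer (k3 = 3.3 × 10⁻⁴ M⁻¹ min⁻¹)
    gas phase ⇌ dissolved gas, rate k4*(csat - [dissolved gas]) (k4 = 0.88 min⁻¹, csat = 3.5 mM)

- a species is counted by the substrate in it: one homo dimer counts as two
- where a step has two of a species, its rate is k times that concentration squared, and two are used at each turn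
- at the start none of the gas is dissolved
- run time (cedar): 4.0 h

* which of these there is most of at the end, counted by the substrate in it, cedar (substrate / product)
* which of these there is most of at the end, counted by the substrate in it, oak (substrate / product)
* the largest of these amounts at the end, in percent of the substrate charged, cedar
* the largest of these amounts at the end, in percent of the substrate charged, oak

Cedar and oak have the same charges and differ in reading time, so the reckoning below serves both.

1. First way to [catalyst]. Added ligand parks catalyst as idle complex. Put both charge balances into the equilibrium and you get a quadratic with linear coefficient 10.8. Its root is [catalyst] = 0.654 mM.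

2. Second way. Freeze [added ligand] at the charge difference, 3.90 mM. That gives [catalyst] = 0.753 mM, which is more than the first way gave.

3. Find the cheat. The second way counts the whole catalyst charge as bound, yet the unbound catalyst has left its ligand free. Put that ligand back, 4.65 mM, and [catalyst] drops to 0.641 mM, beside the first way. Trust 0.654 mM.

4. Freeze the gas. Transfer runs at 0.88 min⁻¹, faster than the use of dissolved gas at the charged substrate, 0.0451 min⁻¹. So [dissolved gas], zero at the start, rises on a time of 1.14 min to close to 3.5 mM, and the substrate falls pseudo-first-order.

5. The clock. The value 10.6 h is the substrate clock, the time in which substrate falls by a factor e at frozen [catalyst] and [dissolved gas].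

6. Read it. Substrate left is 68.4% in cedar and 32.1% in oak. Homo dimer is a small side loss, since the first half-life of substrate by that step alone, 253 h, is longer than the clock. Integrated along the falling substrate, it takes 1.87% in oak. So the reckoning puts oak at 66.0% product, more than substrate, and cedar with substrate in the lead.

The forecast names substrate for cedar at 69% (66% to 72%) and product for oak at 66% (62% to 69%), on the ground that “the substrate decays roughly first order”.

The simulation gives substrate at 68.7% for cedar and product at 65.8% for oak.

Cedar's clock of 10.6 h is longer than its 4.0 h run, and substrate leads there because of the parking as idle complex together with the hour of the reading. In cedar without the parking, product reaches 98.0% against 30.2%; in cedar with the parking but read at 40.0 h, product reaches 95.6%. Now take cedar's neighbour with 0.030 M added ligand. The same quadratic, with coefficient 55.8, gives [catalyst] = 0.144 mM, a clock of 47.8 h and a reckoned 92.0% substrate left. That neighbour holds 91% of its charged substrate.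

Its constants were set for the occasion; the result is computed.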